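**Retrosynthetic overview**

1. The target comes from a bridged hemiketal diol by C8 esterification with (E)-N-methylurocanic acid (made by a Doebner condensation) and a final desilylation at O15.
2. The ten-membered carbocycle and its oxygen bridge are closed last, at C3–C4, by adding a (Z)-vinyllithium to the carbonyl of a γ-butenolide.
3. The butenolide comes from a 2-furylcarbinol by the key sequence: Achmatowicz oxidative ring expansion (furan to pyranone), lactol oxidation, then C7 methyl addition with ring contraction (δ-lactone to γ-butenolide).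
4. The vinyl bromide arm comes from CrCl2 bromo-olefination of the C2 aldehyde with methyl tribromoacetate; the C8 carbinol comes from asymmetric transfer hydrogenation of a furyl ketone.
5. Ring A is made first by a catalytic asymmetric Diels–Alder reaction of a silyl trienol ether (from 2-acetylfuran and tiglic aldehyde) with (E)-4-methylpent-2-enal. Ring order: ring A, pyranone, butenolide, ten-membered ring with the dihydrofuran bridge.

Locants in the names are those of the target skeleton: C1 and C10 are the ring-fusion CH groups; ring A also holds C11(Me)=C12, C13 and C14(iPr); C2=C3 carries C15 (CH2O) on C3; then C4 (hemiketal), C5=C6, C7 (Me, bridging O), C8 (acyloxy CH) and C9 (CH2).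

In step 3 the enantiomer of the oxazaborolidinium catalyst is chosen to expose the enal face that gives the (1R,10R,14R) adduct (usual formyl C–H···O binding model).

**Step 1**
Reactants: 1 2-acetylfuran; 2 (E)-2-methylbut-2-enal
Product: 3 (2E,4E)-1-(furan-2-yl)-4-methylhexa-2,4-dien-1-one
Conditions: NaOH (10% aq), EtOH, 0 °C to rt
Reagents that add atoms: none
Why: Claisen–Schmidt (crossed aldol) condensation of the methyl ketone enolate with the enal, followed by E1cB dehydration, gives the (E,E)-dienone that carries C4 to C13 of the target.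

**Step 2**
Reactants: 3 (2E,4E)-1-(furan-2-yl)-4-methylhexa-2,4-dien-1-one
Product: 4 tert-butyl{[(1Z,3E)-1-(furan-2-yl)-4-methylhexa-1,3,5-trien-1-yl]oxy}dimethylsilane
Conditions: TBSOTf, Et3N, CH2Cl2, −78 to 0 °C
Reagents that add atoms: tert-butyldimethylsilyl trifluoromethanesulfonate, CC(C)(C)[Si](C)(C)OS(=O)(=O)C(F)(F)F
Why: Extended (vinylogous) silyl enol ether formation: O-silylation gives a silyloxy carbenium ion whose only acidic position is the terminal C13 methyl, and deprotonation from the s-trans dienone gives the triene with an (E)-C10=C11 bond.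

**Step 3**
Reactants: 4 tert-butyl{[(1Z,3E)-1-(furan-2-yl)-4-methylhexa-1,3,5-trien-1-yl]oxy}dimethylsilane; 5 (E)-4-methylpent-2-enal
Product: 7 (1R,2R,6R)-2-[2-(furan-2-yl)-2-oxoethyl]-3-methyl-6-(propan-2-yl)cyclohex-3-ene-1-carbaldehyde, via silyl enol ether cycloadduct 6 (not isolated)
Conditions: the appropriate enantiomer of 1-(2-methylphenyl)-3,3-diphenyltetrahydro-1H,3H-pyrrolo[1,2-c][1,3,2]oxazaborole (20 mol%), HN(SO2CF3)2 (17 mol%), CH2Cl2, −78 to −40 °C; then 1 M HCl, THF, 0 °C
Reagents that add atoms: none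
Why: Catalytic enantioselective Diels–Alder reaction (chiral oxazaborolidinium Lewis acid): the electron-rich terminal diene C10=C11–C12=C13 (largest HOMO coefficient at C13) adds to the catalyst-bound s-trans enal with ortho regiochemistry and CHO-endo topology, which puts the C1 formyl group cis to the C10 arm and trans to the C14 isopropyl group, the shielded face of the complex fixes the absolute configuration of C1, C10 and C14, and the acidic work-up hydrolyses the silyl enol ether to the furyl ketone.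

**Step 4**
Reactants: 7 (1R,2R,6R)-2-[2-(furan-2-yl)-2-oxoethyl]-3-methyl-6-(propan-2-yl)cyclohex-3-ene-1-carbaldehyde; 8 methyl tribromoacetate
Product: 9 methyl (2Z)-2-bromo-3-[(1R,2R,6R)-2-[2-(furan-2-yl)-2-oxoethyl]-3-methyl-6-(propan-2-yl)cyclohex-3-en-1-yl]prop-2-enoate
Conditions: CrCl2 (5 equiv), THF, rt
Reagents that add atoms: none
Why: Chromium-mediated Takai-type halo-olefination of an aldehyde with a trihaloacetate: the chromium carbenoid adds only to the aldehyde (the aryl ketone is inert) and anti elimination gives the (Z)-α-bromoacrylate with C1 cis to bromine, under non-basic conditions that do not epimerise C1.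

**Step 5**
Reactants: 9 methyl (2Z)-2-bromo-3-[(1R,2R,6R)-2-[2-(furan-2-yl)-2-oxoethyl]-3-methyl-6-(propan-2-yl)cyclohex-3-en-1-yl]prop-2-enoate
Product: 10 methyl (2Z)-2-bromo-3-[(1R,2R,6R)-2-[(2S)-2-(furan-2-yl)-2-hydroxyethyl]-3-methyl-6-(propan-2-yl)cyclohex-3-en-1-yl]prop-2-enoate
Conditions: RuCl[(S,S)-TsNCHPhCHPhNH2](p-cymene) (1 mol%), HCO2H/Et3N (5:2), CH2Cl2, rt
Reagents that add atoms: none
Why: Noyori asymmetric transfer hydrogenation of the 2-acylfuran: the (S,S) catalyst reduces the aryl ketone under reagent control to the (8S)-carbinol, as it does 2-acetylfuran, and leaves the bromoacrylate and the ring alkene untouched.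

**Step 6**
Reactants: 10 methyl (2Z)-2-bromo-3-[(1R,2R,6R)-2-[(2S)-2-(furan-2-yl)-2-hydroxyethyl]-3-methyl-6-(propan-2-yl)cyclohex-3-en-1-yl]prop-2-enoate
Product: 11 (2Z)-2-bromo-3-[(1R,2R,6R)-2-[(2S)-2-(furan-2-yl)-2-hydroxyethyl]-3-methyl-6-(propan-2-yl)cyclohex-3-en-1-yl]prop-2-en-1-ol
Conditions: i-Bu2AlH (3.5 equiv), CH2Cl2, −78 °C; aqueous Rochelle salt
Reagents that add atoms: none
Why: DIBAL 1,2-reduction of the conjugated ester gives the allylic alcohol (C15) and keeps the (Z)-vinyl bromide geometry.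

**Step 7**
Reactants: 11 (2Z)-2-bromo-3-[(1R,2R,6R)-2-[(2S)-2-(furan-2-yl)-2-hydroxyethyl]-3-methyl-6-(propan-2-yl)cyclohex-3-en-1-yl]prop-2-en-1-ol
Product: 12 C15-O-TBS ether of diol 11 [(1R,8S,10R,14R); (2Z)-vinyl bromide; C8 hydroxyl free]
Conditions: TBSCl (1.05 equiv), imidazole, CH2Cl2, 0 °C
Reagents that add atoms: tert-butyldimethylsilyl chloride, CC(C)(C)[Si](C)(C)Cl
Why: Selective silyl ether protection of the primary allylic hydroxyl over the hindered secondary furylcarbinol leaves the C8 hydroxyl free for the ring expansion.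

**Step 8**
Reactants: 12 C15-O-TBS ether of diol 11
Product: 13 (1R,8S,10R,14R)-pyranone lactol: 6-hydroxy-2H-pyran-3(6H)-one whose C2 (= C8, S) carries the C9 methylene to ring A (C4 lactol epimers)
Conditions: NBS (1.05 equiv), NaHCO3, THF/H2O (4:1), 0 °C
Reagents that add atoms: water, O
Why: Achmatowicz rearrangement (oxidative ring expansion): bromonium attack on the furan and hydration give the (Z)-ene-dione, which recloses through the C8 hydroxyl so that the five-membered furan becomes the six-membered pyranone, with C8 unchanged and the furan reacting much faster than the ring A alkene.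

**Step 9**
Reactants: 13 (1R,8S,10R,14R)-pyranone lactol
Product: 14 (1R,8S,10R,14R)-keto-lactone: (6S)-6-substituted 2H-pyran-2,5(6H)-dione (C4 lactone carbonyl, C7 ketone)
Conditions: PhI(OAc)2 (1.2 equiv), TEMPO (10 mol%), CH2Cl2, rt; used at once
Reagents that add atoms: none
Why: Oxoammonium (TEMPO) oxidation of the lactol to the lactone removes the anomeric hydroxyl, which would ring-open under organometallic conditions, and sets C4 at the carboxyl oxidation level.

**Step 10**
Reactants: 14 (1R,8S,10R,14R)-keto-lactone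
Product: 16 (1R,7S,8S,10R,14R)-butenolide: (5S)-5-[(1S)-1-hydroxy-2-(ring A)ethyl]-5-methylfuran-2(5H)-one with the C1 arm (Z)-CH=C(Br)CH2OTBS, via δ-lactone tertiary alkoxide 15 (not isolated)
Conditions: MeLi, CeCl3, THF, −78 °C, then 0 °C; pH 7 buffer
Reagents that add atoms: methyllithium, [Li]C
Why: Chemoselective organocerium 1,2-addition to the C7 ketone (not the lactone, no enolisation at C8) from the face anti to the C9 substituent of the nearly flat ring sets C7 (S, oxygen cis to C9), and on warming the tertiary alkoxide attacks the lactone carbonyl in a 1,4 O-to-O acyl shift (translactonisation) that contracts the six-membered δ-lactone to the five-membered γ-butenolide and frees the C8 hydroxyl; either lactone would converge on the same bridged hemiketal in step 11.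

**Step 11**
Reactants: 16 (1R,7S,8S,10R,14R)-butenolide
Product: 18 (1S,4R,7S,8S,10R,14R)-bridged hemiketal diol: the target skeleton with free C4 and C8 hydroxyls and C15-O-TBS, via vinyllithium alkoxide 17 (not isolated)
Conditions: t-BuLi (3.1 equiv), THF/Et2O (1:1), −95 °C, 0.002 M, slow addition of 16; H2O
Reagents that add atoms: none
Why: Proposed new method: an anionic Parham-type macrocyclisation in which bromine–lithium exchange at −95 °C (faster than t-BuLi addition to a lactone) gives the configurationally stable (Z)-vinyllithium, the neighbouring C8 lithium alkoxide holds it near the butenolide, and it adds 1,2 to the lactone carbonyl from the only face the tether can reach, forming C3–C4 and the ten-membered ring, so that the lithium hemiketalate (no nucleophile is left to over-add) gives on quench the bridged 2,5-dihydrofuran-2-ol with C3 and C8 necessarily cis (4R); the closest known reactions are Parham cyclisations of aryl- or vinyllithiums onto esters in small rings and the lithium acetylide–aldehyde closure of this ten-membered ring.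

**Step 12**
Reactants: 19 1-methyl-1H-imidazole-4-carbaldehyde; 20 malonic acid
Product: 21 (2E)-3-(1-methyl-1H-imidazol-4-yl)prop-2-enoic acid
Conditions: pyridine, piperidine (cat.), 100 °C
Reagents that add atoms: none
Why: Knoevenagel–Doebner condensation with decarboxylation gives the (E)-acrylic acid.

**Step 13**
Reactants: 18 (1S,4R,7S,8S,10R,14R)-bridged hemiketal diol; 21 (2E)-3-(1-methyl-1H-imidazol-4-yl)prop-2-enoic acid
Product: 23 C15-O-TBS ether of the target, via mixed anhydride 22 (not isolated)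
Conditions: 21, 2,4,6-trichlorobenzoyl chloride, Et3N, THF, rt; then 18, DMAP, toluene, 40 °C
Reagents that add atoms: none
Why: Yamaguchi esterification: DMAP-mediated acyl transfer from the mixed anhydride acylates the secondary C8 hydroxyl, the tertiary C4 hemiketal hydroxyl being too hindered, and any six-ring hemiketal tautomer (O8 on C4) equilibrates through the open hydroxy-enone and is funnelled to the five-ring ester.

**Step 14**
Reactants: 23 C15-O-TBS ether of the target
Product: 24 CNP0196085.1 [(1S,4R,7S,8S,10R,14R); (2Z), (5Z), (E)-urocanate]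
Conditions: HF·pyridine, pyridine, THF, 0 °C
Reagents that add atoms: none
Why: Buffered fluoride desilylation cleaves the primary silyl ether without touching the urocanate ester or the hemiketal.

**Compound list**

1 | 2-acetylfuran | CC(=O)c1ccco1 | starting material
2 | (E)-2-methylbut-2-enal | C/C=C(C)/C=O | starting material
3 | (2E,4E)-1-(furan-2-yl)-4-methylhexa-2,4-dien-1-one | C/C=C(C)/C=C/C(=O)c1ccco1 | intermediate
4 | tert-butyl{[(1Z,3E)-1-(furan-2-yl)-4-methylhexa-1,3,5-trien-1-yl]oxy}dimethylsilane | C=C/C(C)=C/C=C(\O[Si](C)(C)C(C)(C)C)c1ccco1 | intermediate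
5 | (E)-4-methylpent-2-enal | CC(C)/C=C/C=O | starting material
6 | (1R,2R,6R)-2-[(Z)-2-{[tert-butyl(dimethyl)silyl]oxy}-2-(furan-2-yl)ethenyl]-3-methyl-6-(propan-2-yl)cyclohex-3-ene-1-carbaldehyde | CC1=CC[C@H](C(C)C)[C@@H](C=O)[C@H]1/C=C(\O[Si](C)(C)C(C)(C)C)c1ccco1 | intermediate (not isolated)
7 | (1R,2R,6R)-2-[2-(furan-2-yl)-2-oxoethyl]-3-methyl-6-(propan-2-yl)cyclohex-3-ene-1-carbaldehyde | CC1=CC[C@H](C(C)C)[C@@H](C=O)[C@H]1CC(=O)c1ccco1 | intermediate
8 | methyl tribromoacetate | COC(=O)C(Br)(Br)Br | starting material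
9 | methyl (2Z)-2-bromo-3-[(1R,2R,6R)-2-[2-(furan-2-yl)-2-oxoethyl]-3-methyl-6-(propan-2-yl)cyclohex-3-en-1-yl]prop-2-enoate | CC1=CC[C@H](C(C)C)[C@@H](/C=C(/C(=O)OC)Br)[C@H]1CC(=O)c1ccco1 | intermediate
10 | methyl (2Z)-2-bromo-3-[(1R,2R,6R)-2-[(2S)-2-(furan-2-yl)-2-hydroxyethyl]-3-methyl-6-(propan-2-yl)cyclohex-3-en-1-yl]prop-2-enoate | CC1=CC[C@H](C(C)C)[C@@H](/C=C(/C(=O)OC)Br)[C@H]1C[C@H](O)c1ccco1 | intermediate
11 | (2Z)-2-bromo-3-[(1R,2R,6R)-2-[(2S)-2-(furan-2-yl)-2-hydroxyethyl]-3-methyl-6-(propan-2-yl)cyclohex-3-en-1-yl]prop-2-en-1-ol | CC1=CC[C@H](C(C)C)[C@@H](/C=C(/CO)Br)[C@H]1C[C@H](O)c1ccco1 | intermediate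
12 | C15-O-TBS ether of 11 [(1R,8S,10R,14R); (2Z)-vinyl bromide; free (8S)-furylcarbinol] | CC1=CC[C@H](C(C)C)[C@@H](/C=C(/CO[Si](C)(C)C(C)(C)C)Br)[C@H]1C[C@H](O)c1ccco1 | intermediate
13 | (1R,8S,10R,14R)-pyranone lactol: 6-hydroxy-2H-pyran-3(6H)-one with C2 (= C8) bearing the C9 methylene to ring A; C4 epimers | CC1=CC[C@H](C(C)C)[C@@H](/C=C(/CO[Si](C)(C)C(C)(C)C)Br)[C@H]1C[C@@H]1OC(O)C=CC1=O | intermediate
14 | (1R,8S,10R,14R)-keto-lactone: (6S)-6-substituted 2H-pyran-2,5(6H)-dione | CC1=CC[C@H](C(C)C)[C@@H](/C=C(/CO[Si](C)(C)C(C)(C)C)Br)[C@H]1C[C@@H]1OC(=O)C=CC1=O | intermediate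
15 | (1R,7S,8S,10R,14R)-δ-lactone tertiary alkoxide (drawn as the alcohol): (5S,6S)-5-hydroxy-5-methyl-6-substituted 5,6-dihydro-2H-pyran-2-one | CC1=CC[C@H](C(C)C)[C@@H](/C=C(/CO[Si](C)(C)C(C)(C)C)Br)[C@H]1C[C@@H]1OC(=O)C=C[C@]1(C)O | intermediate (not isolated)
16 | (1R,7S,8S,10R,14R)-butenolide: (5S)-5-[(1S)-1-hydroxy-2-(ring A)ethyl]-5-methylfuran-2(5H)-one | CC1=CC[C@H](C(C)C)[C@@H](/C=C(/CO[Si](C)(C)C(C)(C)C)Br)[C@H]1C[C@H](O)[C@@]1(C)OC(=O)C=C1 | intermediate
17 | C3-lithio C8-lithium alkoxide of 16 (configuration as in 16; (Z)-vinyllithium) | CC1=CC[C@H](C(C)C)[C@@H](/C=C(/CO[Si](C)(C)C(C)(C)C)[Li])[C@H]1C[C@H](O[Li])[C@@]1(C)OC(=O)C=C1 | intermediate (not isolated)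
18 | (1S,4R,7S,8S,10R,14R)-bridged hemiketal diol with C15-O-TBS (C1 is S by a change in CIP priorities only) | CC1=CC[C@H](C(C)C)[C@H]2/C=C(/CO[Si](C)(C)C(C)(C)C)[C@@]3(O)C=C[C@](C)(O3)[C@@H](O)C[C@@H]12 | intermediate
19 | 1-methyl-1H-imidazole-4-carbaldehyde | Cn1cnc(C=O)c1 | starting material
20 | malonic acid | OC(=O)CC(=O)O | starting material
21 | (2E)-3-(1-methyl-1H-imidazol-4-yl)prop-2-enoic acid | Cn1cnc(/C=C/C(=O)O)c1 | intermediate
22 | mixed anhydride of 21 with 2,4,6-trichlorobenzoic acid | Cn1cnc(/C=C/C(=O)OC(=O)c2c(Cl)cc(Cl)cc2Cl)c1 | intermediate (not isolated)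
23 | C15-O-TBS ether of the target (1S,4R,7S,8S,10R,14R) | CC1=CC[C@H](C(C)C)[C@H]2/C=C(/CO[Si](C)(C)C(C)(C)C)[C@@]3(O)C=C[C@](C)(O3)[C@@H](OC(=O)/C=C/c3cn(C)cn3)C[C@@H]12 | intermediate
24 | CNP0196085.1 (1S,4R,7S,8S,10R,14R) | CC1=CC[C@H](C(C)C)[C@H]2/C=C(/CO)[C@@]3(O)C=C[C@](C)(O3)[C@@H](OC(=O)/C=C/c3cn(C)cn3)C[C@@H]12 | target

**Step count and risks**

Total steps: 14. Longest linear sequence: 13 (steps 1 to 11, 13 and 14; step 12 makes the side-chain acid).

The step most likely to fail is step 11, the proposed new macrocyclisation. t-BuLi may add to the butenolide before exchange, the vinyllithium may lose silyloxide to give an allene, or oligomers may form. The fallback uses known chemistry, sets out from 16 and comes back at 18. i-Bu2AlH at −78 °C reduces the butenolide carbonyl of 16 to the lactol F5. The open (Z)-γ-hydroxy-enal form of F5 is closed by a Nozaki–Hiyama–Kishi reaction between the vinyl bromide and the C4 aldehyde (CrCl2, NiCl2 cat., DMSO/THF, 0.003 M) to give the ten-membered C4 carbinol triol F6. MnO2 then oxidises only the bis-allylic C4 carbinol, and the resulting (Z)-hydroxy-dienone closes by itself to hemiketal 18.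

The second is step 3. The trienol ether could react through the wrong diene, give open-chain Mukaiyama–Michael products, or give low enantioselectivity with the β-branched enal. The fallback sets out from 3 and comes back at 7. Kinetic α-protonation of the lithium trienolate of 3 (LDA, THF/HMPA, −78 °C; AcOH) gives the deconjugated dienone (E)-1-(furan-2-yl)-4-methylhexa-3,5-dien-1-one F1. This ordinary 1,3-diene is then used in an iminium-catalysed Diels–Alder reaction with 5 (first-generation MacMillan catalyst (5S)-5-benzyl-2,2,3-trimethylimidazolidin-4-one hydrochloride, MeCN/H2O, 0 °C), which gives 7 directly.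

The third is step 10. The keto-lactone 14 can enolise at C8 toward a hydroxy-pyranone (loss of the C8 centre), suffer conjugate addition, or fail to translactonise cleanly. The fallback sets out from 13 and comes back at 16, and it inverts the order of oxidation and methylation. Lactol 13 is locked with MeOH and PPTS as the methyl pyranoside F2. MeLi/CeCl3 adds to its C7 ketone anti to the C8 side chain to give the tertiary alcohol F3. Aqueous acetic acid in THF frees the lactol F4, PhI(OAc)2 with TEMPO oxidises it to lactone 15, and a trace of DBU completes the shift to 16.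

**Further compounds**

F1 | step 3 | (E)-1-(furan-2-yl)-4-methylhexa-3,5-dien-1-one | C=C/C(C)=C/CC(=O)c1ccco1
F2 | step 10 | methyl pyranoside of 13: 6-methoxy-2H-pyran-3(6H)-one (1R,8S,10R,14R; C4 epimers) | CC1=CC[C@H](C(C)C)[C@@H](/C=C(/CO[Si](C)(C)C(C)(C)C)Br)[C@H]1C[C@@H]1OC(OC)C=CC1=O
F3 | step 10 | C7 tertiary alcohol of F2: 6-methoxy-3-methyl-3,6-dihydro-2H-pyran-3-ol (1R,7S,8S,10R,14R) | CC1=CC[C@H](C(C)C)[C@@H](/C=C(/CO[Si](C)(C)C(C)(C)C)Br)[C@H]1C[C@@H]1OC(OC)C=C[C@]1(C)O
F4 | step 10 | lactol from F3: 3-methyl-3,6-dihydro-2H-pyran-3,6-diol (1R,7S,8S,10R,14R) | CC1=CC[C@H](C(C)C)[C@@H](/C=C(/CO[Si](C)(C)C(C)(C)C)Br)[C@H]1C[C@@H]1OC(O)C=C[C@]1(C)O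
F5 | step 11 | lactol from 16: 5-[(1S)-1-hydroxy-2-(ring A)ethyl]-5-methyl-2,5-dihydrofuran-2-ol (1R,7S,8S,10R,14R; C4 epimers) | CC1=CC[C@H](C(C)C)[C@@H](/C=C(/CO[Si](C)(C)C(C)(C)C)Br)[C@H]1C[C@H](O)[C@@]1(C)OC(O)C=C1
F6 | step 11 | ten-membered (2Z,5Z)-C4 carbinol triol with C15-O-TBS (1S,7S,8S,10R,14R; C4 epimers) | CC1=CC[C@H](C(C)C)[C@H]2/C=C(/CO[Si](C)(C)C(C)(C)C)C(O)/C=C\[C@](C)(O)[C@@H](O)C[C@@H]12
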